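**In the vessel.** This closed, stirred flask was charged with 0.010 M of starting material. Part of the charge ends up in the pair of target and isomer of the product A, and the question is how that pair divides.

| flask | starting material | remark | time |
|---|---|---|---|
| Sunday's | 0.0050 M | run made earlier |  |
| Wednesday's | 0.020 M | run made earlier |  |
| flask | 0.010 M |  | 15 min |

- Sunday's (time / min: target / %, isomer of the product A / %): 5.00: 20.4, 11.7; 10.0: 18.2, 13.5; 15.0: 17.7, 13.9; 20.0: 17.0, 15.2
- Wednesday's (time / min: target / %, isomer of the product A / %): 5.00: 10.5, 5.9; 10.0: 9.3, 6.2; 15.0: 8.2, 7.6; 20.0: 7.7, 7.2

(readings scatter by 0.3 percentage points)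

1. ratio of target to isomer of the product A at 2.5 s
2. ratio of target to isomer of the product A at 50 s
3. ratio of target to isomer of the product A at 15 min
4. which of target and isomer of the product A there is more of at 15 min

- a reading or a percentage of target counts all its forms, free or not

**The fork.** Follow one molecule that has reached the pair: its odds of being target are r, the amount of target over that of isomer of the product A. Pooled over their four readings, Sunday's run gives r = 1.35 and Wednesday's 1.33, about equal, although their charges were 0.0050 M and 0.020 M.

**For the bench.** Between these two runs the charge left r about where it was: at 15.0 min it shows in the pair's size, 31.6% on Sunday against 15.8% on Wednesday. Time moves r instead, with the two runs together giving 1.76 at 5.00 min. The two early asked times should therefore stand higher than that. The same pooling at 15.0 min gives the pair ratio r15, the selectivity between the two read at that time, of 1.20. It is greater than one, so target should lead at 15 min.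

**The forecast.** The forecast gives 2.45, 2.3 and 1.2, and says “target still leads slightly”.

**The flask.** The flask gives 3.14 at 2.5 s, 2.83 at 50 s and 1.23 at 15 min, with target at 12.6% and isomer of the product A at 10.3%.

    starting material ⇌ target (K = 2.40, k = 0.00410 /s)
    starting material ⇌ isomer of the product A (K = 3.10, k = 0.00130 /s)
    starting material ⇌ third isomer (K = 0.380, k = 5.00 × 10⁻⁴ /s)
    2 starting material → homo dimer (k = 0.990 /M/s)
    crystals ⇌ target, rate k5*(cs5 - [target]) while solid is left; crystals form when [target] > cs5 (solubility = 7.90 mM, k = 0.470 /s)
    target ⇌ isomer of the product B (K = 0.670, k = 0.00280 /s)

The forward half-life of dissolved target into isomer of the product B is 4.1 min, shorter than the 15 min of the run. The reading r15 = 1.20 stands beside the flask's 1.23. At 15 min the neighbour flask, charged with 0.0025 M, stands at 1.26, above the 1.20 of r15.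

The runs are simulated with made-up constants.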